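## The problem

Compound 18 is an achiral flavone. Ring C is a 4-pyranone carrying the guaiacyl ring B at C2 and a methoxy group at C3. Ring A is fused at C4a–C8a and bears oxygen at C5, C7 and C8, with its only hydrogen at C6. With no stereocentre to set, the task is regiochemical: six oxygens of three kinds (four methyl ethers, one prenyl ether at C7, one free phenol at C4') must be told apart. The C5 oxygen is peri to the C4 carbonyl, so as a phenol it is chelated and slow to alkylate, and as a methyl ether it is the first to be lost to Lewis acids; Lewis-acidic deprotections are therefore excluded late in the route. The prenyl ether tolerates neither strong acid nor hydrogenolysis and can undergo Claisen rearrangement on strong heating, so it has to come late and the last deprotection has to be neutral. The feature that opens a short route is the pattern of ring A itself: the C5 and C8 oxygens are para (a hydroquinone dimethyl ether), a third oxygen sits at C7 and hydrogen at C6. This is the pattern a 3-alkoxy-4-hydroxycyclobutenone supplies as C5–C6–C7–C8 when it ring-expands onto a C=C bond, and that bond (C4a=C8a) is the C5=C6 bond of a preformed 4-pyranone ring C.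

## Retrosynthesis

**Endgame, 18 back to 15 (O–Si, O–prenyl and O–tert-butyl bonds).** The free C4' phenol of 18 is released last from the triisopropylsilyl ether 17 with buffered fluoride, which touches neither the prenyl ether nor the methyl ethers. The prenyl group of 17 is attached to the single free phenol of 16. That phenol is unmasked from the tert-butyl ether 15 by acidolysis, which methyl ethers and a hindered aryl silyl ether survive. Acid before prenyl and fluoride after is the only safe order. A benzyl or isopropyl group at C7 would need hydrogenolysis or a boron halide, which would endanger the prenyl group or the C5 methyl ether.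

**15 back to 14 (two O–CH3 bonds).** Both methyl groups at C5 and C8 are removed together, giving the hydroquinone 14. Introducing them in one operation costs a single step. It asks that the chelated C5 hydroxyl be alkylated completely without loss of the silyl ether.

**14 back to 11 (C4a–C5 bond, ring A).** Cutting C4a–C5 and unfolding C5–C8 into a four-membered ring gives the cyclobutenone carbinol 11, by way of the vinylketene 12 and the dienone 13. This cut is preferred to a C-ring closure (O1–C8a or C4–C4a) because ring A then needs no prefabricated tetra-oxygenated benzene. Its oxygens arrive already differentiated: tert-butoxy at C7, hydroxyl at C5 and C8, hydrogen at C6. The forward reaction must open the four-membered ring with the hydroxyl turning outward and close onto pyranone C5 through carbon.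

**11 back to 6 and 9 (C8–C8a bond).** The carbinol carbon is cut from pyranone C6, giving the 2-aryl-3-methoxy-4-pyranone 6 (as its C6 anion 10) and the semisquarate 9. Both halves are small and the junction is a single 1,2-addition. It requires metalation of 6 at C6 only, and attack on the carbonyl of 9 that is flanked by the tert-butoxy-bearing carbon. That regiochemistry places hydrogen at C6 and the alkoxy group at C7 of ring A.

**9 back to 7.** The semisquarate 9 comes from commercial di-tert-butyl squarate 7 by hydride addition (adduct 8) and loss of one tert-butoxy group with carbonyl transposition. The tert-butyl group is kept, and not isopropyl or methyl, because it alone can later be removed from C7 beside the C5 methyl ether.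

**6 back to 3 and 5, then to 1 and 4 (C2–C1' bond).** The biaryl-type bond between ring C and ring B is cut to the 2-bromopyranone 3 and the arylboronate 5. Bromide 3 comes from commercial 3-hydroxy-4-pyranone 1 through its 2-bromo derivative 2, and 5 from the commercial phenol boronate 4 by silylation. A furan ring-expansion route from an aryl furyl carbinol was weighed against this. It reaches the same pyranone, but one oxidation level short of the 3-hydroxy-4-pyranone, and the extra halogen-based oxidation would compete with halogenation of the electron-rich ring B. The cross-coupling needs only that the vinylogous acyl bromide couple faster than it hydrolyses.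

## Roads not taken

**Alternative 1:** The cut is O1–C8a. The open-chain diketone A1 would be oxidised in ring A by a tetravalent cerium oxidant to a 2-acylbenzoquinone. Its enol oxygen would add to C8a, and reoxidation would give the flavone-5,8-quinone A2.
- Merits: ring A comes from a simple 1,2,4-trioxygenated benzene, A1 is assembled by classical acylation chemistry, the prenyl ether is already in place, and no pyranone has to be metalated. In its assembly steps this road is better precedented than the chosen one.
- Weak points: the oxidant must choose ring A over the equally electron-rich guaiacyl ring B and spare the trisubstituted prenyl alkene. A2 has C5 and C8 at the quinone level, so a reduction and the same double methylation still follow. In A2 the C7 prenyloxy group is a vinylogous ester on a quinone and open to addition–elimination. The acetal on O4' must finally be removed with acid in the presence of the prenyl ether.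
- Comparison: the chosen plan forms ring A under neutral thermal conditions with no oxidant, delivers the hydroquinone level directly, and introduces the prenyl group only after every acidic step.

**Alternative 2:** The cut is C4–C4a. The aryloxyacrylic acid A3, activated as a mixed anhydride with a perfluorinated anhydride, would acylate ring A at C4a to give the chromone A4.
- Merits: only one ortho position of the aryl ether is free, so the ring closure is regiochemically unambiguous. A4 arrives with all four methyl ethers, including the one at C5, so no chelated phenol has to be methylated. In these two respects this road is better than the chosen one.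
- Weak points: A3 needs a 1,2,3,5-tetraoxygenated phenol with three different oxygen substituents and a tetrasubstituted enol ether of defined geometry (carboxyl cis to aryloxy). Under the acidic activation the alkene can isomerise and the acylium ion can then attack ring B to give an indenone. The benzyl group must be hydrogenolysed before prenylation, and the sulfonate is removed with base at the end.
- Comparison: the chosen plan builds the whole oxygen pattern of ring A in one step from a purchased squarate, with fragments two to three steps from catalogue compounds, and ends with a neutral deprotection.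

**Alternative 3:** The cuts are C5–C6, C7–C8 and C8–C8a. The chromium carbene complex A5, carried on pyranone C5, would react with the alkynylboronate A6 in a Dötz benzannulation to give the 4-methoxyphenol A7.
- Merits: three ring bonds form at once. C5 arrives as a methyl ether and C8 as a free phenol, and boron marks C7 for later oxidation. The C5 ether is obtained without alkylating a chelated phenol, an advantage over the chosen plan.
- Weak points: A5 needs a stoichiometric chromium carbonyl and a metalated pyranone carbon next to the C4 carbonyl. That carbonyl can chelate chromium after CO loss and stall or divert the annulation. A7 still needs methylation at C8, oxidation of the C–B bond, prenylation and acidic removal of the acetal beside the prenyl ether.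
- Comparison: the differentiation of C5 from C8 is of little use because both end as methyl ethers. The chosen plan uses no stoichiometric transition metal and the same number of steps after ring formation.

Key step: step 7

Assumption: compounds 1, 4 and 7 are taken as catalogue chemicals; the chiral intermediates 8, 11 and 13 are racemic, which is immaterial because 18 has no stereocentre.

## Route

**Step 1**
Reactants: 1 3-hydroxy-4H-pyran-4-one
Product: 2 2-bromo-3-hydroxy-4H-pyran-4-one
Conditions: NBS (1.0 equiv), MeCN, 0 °C to rt
Reagents that add atoms: N-bromosuccinimide, O=C1CCC(=O)N1Br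
Why: Electrophilic bromination of the enol at its β-carbon C2, the position at which 3-hydroxy-4-pyranones react with electrophiles (aldol, Mannich, halogenation); one equivalent at low temperature should stop at the monobromide.

**Step 2**
Reactants: 2 2-bromo-3-hydroxy-4H-pyran-4-one
Product: 3 2-bromo-3-methoxy-4H-pyran-4-one
Conditions: MeI, K2CO3, acetone, 40 °C
Reagents that add atoms: iodomethane, CI
Why: Williamson O-methylation of an acidic enolic hydroxyl; no other nucleophilic site is present.

**Step 3**
Reactants: 4 2-methoxy-4-(4,4,5,5-tetramethyl-1,3,2-dioxaborolan-2-yl)phenol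
Product: 5 triisopropyl[2-methoxy-4-(4,4,5,5-tetramethyl-1,3,2-dioxaborolan-2-yl)phenoxy]silane
Conditions: i-Pr3SiCl, imidazole, DMF, rt
Reagents that add atoms: chlorotriisopropylsilane, CC(C)[Si](Cl)(C(C)C)C(C)C
Why: Standard silylation of a phenol; protecting before the coupling keeps a phenoxide from displacing bromide from 3 by addition–elimination.

**Step 4**
Reactants: 3 2-bromo-3-methoxy-4H-pyran-4-one; 5 triisopropyl[2-methoxy-4-(4,4,5,5-tetramethyl-1,3,2-dioxaborolan-2-yl)phenoxy]silane
Product: 6 3-methoxy-2-[3-methoxy-4-(triisopropylsilyloxy)phenyl]-4H-pyran-4-one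
Conditions: Pd(PPh3)4 (5 mol %), K2CO3, 1,4-dioxane/H2O, 80 °C
Reagents that add atoms: none
Why: Suzuki–Miyaura coupling; zerovalent palladium inserts readily into the C–Br bond of a vinylogous acyl bromide, and aqueous carbonate is mild enough for the pyranone ring and the hindered aryl silyl ether.

**Step 5**
Reactants: 7 3,4-di-tert-butoxycyclobut-3-ene-1,2-dione
Product: 9 3-tert-butoxycyclobut-3-ene-1,2-dione, via aluminium alkoxide of 2,3-di-tert-butoxy-4-hydroxycyclobut-2-enone 8 (not isolated)
Conditions: LiAlH(OtBu)3, THF, −78 °C; then (CF3CO)2O, −78 to 0 °C; aq. NaHCO3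
Reagents that add atoms: none
Why: The hindered hydride adds once to a squarate carbonyl; trifluoroacetylation of the alkoxide and ionisation give an alkoxy-stabilised cation that sheds its tert-butyl group, which is the established squarate-to-semisquarate conversion and avoids aqueous mineral acid that would cleave the remaining tert-butyl ether; the stereocentre of 8 is racemic and disappears.

**Step 6**
Reactants: 6 3-methoxy-2-[3-methoxy-4-(triisopropylsilyloxy)phenyl]-4H-pyran-4-one; 9 3-tert-butoxycyclobut-3-ene-1,2-dione
Product: 11 racemic 6-(2-tert-butoxy-1-hydroxy-4-oxocyclobut-2-en-1-yl)-3-methoxy-2-[3-methoxy-4-(triisopropylsilyloxy)phenyl]-4H-pyran-4-one, via 6-lithiopyranone 10 (not isolated)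
Conditions: lithium 2,2,6,6-tetramethylpiperidide (from the amine and n-BuLi), THF, −78 °C; cannulate into 9 (1.3 equiv), THF, −78 °C; aq. NH4Cl
Reagents that add atoms: none
Why: C6–H is the only ring C–H next to the ring oxygen and should be removed by the hindered amide, as in C2 lithiation of 3-substituted chromones and C6 lithiation of uracils; the organolithium adds 1,2 to the more electrophilic carbonyl of 9, the one attached to the tert-butoxy-bearing carbon and not part of the vinylogous ester, as organolithiums do with alkoxycyclobutenediones. The carbinol stereocentre forms racemic and is destroyed in step 7.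

**Step 7**
Reactants: 11 racemic 6-(2-tert-butoxy-1-hydroxy-4-oxocyclobut-2-en-1-yl)-3-methoxy-2-[3-methoxy-4-(triisopropylsilyloxy)phenyl]-4H-pyran-4-one
Product: 14 7-tert-butoxy-5,8-dihydroxy-3-methoxy-2-[3-methoxy-4-(triisopropylsilyloxy)phenyl]-4H-chromen-4-one, via vinylketene 12 (not isolated), via 4aH-chromene-4,5-dione 13 (not isolated)
Conditions: toluene (degassed), 110 °C, Ar
Reagents that add atoms: none
Why: Heating opens the cyclobutenone by a conrotatory four-electron electrocyclic cleavage of the bond between the carbinol carbon and the carbonyl carbon; the hydroxyl, as the donor, rotates outward, so the pyranonyl group turns inward and lies cis to the ketene in 12. The ketene C=C, the enol C=C and the pyranone C5=C6 bond then form a hexatriene that closes ring A by a thermally allowed disrotatory six-electron electrocyclization, joining the ketene carbon to pyranone C5 (C4a–C5 of the flavone) and giving dienone 13. In 13 the C4a hydrogen lies between two carbonyl groups, so enolisation is fast and irreversible and gives the aromatic hydroquinone 14; the C4a stereocentre of 13 is transient and no stereocentre remains. The closest known reaction is the Moore rearrangement of 4-alkenyl-, 4-aryl- and 4-heteroaryl-4-hydroxycyclobutenones to hydroquinones, here with the pyranone C5=C6 bond in the role of the alkene or arene bond. That bond is an enol ether whose β-carbon C5 is nucleophilic, which matches the electrophilic ketene carbon. The step needs closure through carbon and not through the hydroxyl oxygen (butenolide), which the outward rotation of the hydroxyl secures, and it needs a single closure site, which is given because C5 is the only position cis-disposed to the ketene. The oxygen pattern (tert-butoxy at C7, hydrogen at C6, hydroxyls at C5 and C8) is fixed by the constitution of 11; exclusion of air keeps the product at the hydroquinone level.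

**Step 8**
Reactants: 14 7-tert-butoxy-5,8-dihydroxy-3-methoxy-2-[3-methoxy-4-(triisopropylsilyloxy)phenyl]-4H-chromen-4-one
Product: 15 7-tert-butoxy-3,5,8-trimethoxy-2-[3-methoxy-4-(triisopropylsilyloxy)phenyl]-4H-chromen-4-one
Conditions: Me2SO4 (excess), K2CO3, acetone (dry), reflux
Reagents that add atoms: dimethyl sulfate, COS(=O)(=O)OC
Why: Williamson methylation under the usual forcing conditions for chelated 5-hydroxyflavones; the aryl tert-butyl ether is inert to base and the triisopropylsilyl ether is the most base-stable common silyl ether in an anhydrous, non-hydroxylic medium.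

**Step 9**
Reactants: 15 7-tert-butoxy-3,5,8-trimethoxy-2-[3-methoxy-4-(triisopropylsilyloxy)phenyl]-4H-chromen-4-one
Product: 16 7-hydroxy-3,5,8-trimethoxy-2-[3-methoxy-4-(triisopropylsilyloxy)phenyl]-4H-chromen-4-one
Conditions: CF3CO2H, CH2Cl2, 0 °C to rt
Reagents that add atoms: none
Why: Acidolysis of an aryl tert-butyl ether by loss of the tert-butyl cation as isobutene; methyl ethers and the hindered aryl silyl ether are stable to a Brønsted acid of this strength, and no Lewis acid that could strip the C5 methyl group is used.

**Step 10**
Reactants: 16 7-hydroxy-3,5,8-trimethoxy-2-[3-methoxy-4-(triisopropylsilyloxy)phenyl]-4H-chromen-4-one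
Product: 17 3,5,8-trimethoxy-2-[3-methoxy-4-(triisopropylsilyloxy)phenyl]-7-(3-methylbut-2-enyloxy)-4H-chromen-4-one
Conditions: prenyl bromide, K2CO3, acetone, rt
Reagents that add atoms: 1-bromo-3-methylbut-2-ene, CC(C)=CCBr
Why: Williamson alkylation of the C7 phenol, the most acidic flavone hydroxyl (vinylogous to the C4 carbonyl) and the only free one; mild conditions favour O- over C-prenylation.

**Step 11**
Reactants: 17 3,5,8-trimethoxy-2-[3-methoxy-4-(triisopropylsilyloxy)phenyl]-7-(3-methylbut-2-enyloxy)-4H-chromen-4-one
Product: 18 2-(4-hydroxy-3-methoxyphenyl)-3,5,8-trimethoxy-7-(3-methylbut-2-enyloxy)-4H-chromen-4-one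
Conditions: Bu4NF, AcOH, THF, 0 °C
Reagents that add atoms: none
Why: Fluoride cleaves the aryl O–Si bond; the acetic acid buffer keeps the liberated phenoxide protonated, and the prenyl and methyl ethers are inert to fluoride.

## Compound list

1 | 3-hydroxy-4H-pyran-4-one (pyromeconic acid) | O=c1ccocc1O | starting material
2 | 2-bromo-3-hydroxy-4H-pyran-4-one | O=c1ccoc(Br)c1O | intermediate
3 | 2-bromo-3-methoxy-4H-pyran-4-one | COc1c(Br)occc1=O | intermediate
4 | 2-methoxy-4-(4,4,5,5-tetramethyl-1,3,2-dioxaborolan-2-yl)phenol | COc1cc(B2OC(C)(C)C(C)(C)O2)ccc1O | starting material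
5 | triisopropyl[2-methoxy-4-(4,4,5,5-tetramethyl-1,3,2-dioxaborolan-2-yl)phenoxy]silane | COc1cc(B2OC(C)(C)C(C)(C)O2)ccc1O[Si](C(C)C)(C(C)C)C(C)C | intermediate
6 | 3-methoxy-2-[3-methoxy-4-(triisopropylsilyloxy)phenyl]-4H-pyran-4-one | COc1c(-c2ccc(O[Si](C(C)C)(C(C)C)C(C)C)c(OC)c2)occc1=O | intermediate
7 | 3,4-di-tert-butoxycyclobut-3-ene-1,2-dione (di-tert-butyl squarate) | CC(C)(C)OC1=C(OC(C)(C)C)C(=O)C1=O | starting material
8 | racemic 2,3-di-tert-butoxy-4-hydroxycyclobut-2-en-1-one (present as its aluminium alkoxide) | O=C1C(OC(C)(C)C)=C(OC(C)(C)C)C1O | intermediate (not isolated)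
9 | 3-tert-butoxycyclobut-3-ene-1,2-dione | O=C1C=C(OC(C)(C)C)C1=O | intermediate
10 | 6-lithio-3-methoxy-2-[3-methoxy-4-(triisopropylsilyloxy)phenyl]-4H-pyran-4-one | [Li]c1cc(=O)c(OC)c(-c2ccc(O[Si](C(C)C)(C(C)C)C(C)C)c(OC)c2)o1 | intermediate (not isolated)
11 | racemic 6-(2-tert-butoxy-1-hydroxy-4-oxocyclobut-2-en-1-yl)-3-methoxy-2-[3-methoxy-4-(triisopropylsilyloxy)phenyl]-4H-pyran-4-one | O=C1C=C(OC(C)(C)C)C1(O)c1cc(=O)c(OC)c(-c2ccc(O[Si](C(C)C)(C(C)C)C(C)C)c(OC)c2)o1 | intermediate
12 | 6-[(1Z)-2-tert-butoxy-1-hydroxy-4-oxobuta-1,3-dien-1-yl]-3-methoxy-2-[3-methoxy-4-(triisopropylsilyloxy)phenyl]-4H-pyran-4-one (vinylketene) | O=C=C/C(OC(C)(C)C)=C(/O)c1cc(=O)c(OC)c(-c2ccc(O[Si](C(C)C)(C(C)C)C(C)C)c(OC)c2)o1 | intermediate (not isolated)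
13 | racemic 7-tert-butoxy-8-hydroxy-3-methoxy-2-[3-methoxy-4-(triisopropylsilyloxy)phenyl]-4aH-chromene-4,5-dione | O=C1C=C(OC(C)(C)C)C(O)=C2OC(c3ccc(O[Si](C(C)C)(C(C)C)C(C)C)c(OC)c3)=C(OC)C(=O)C12 | intermediate (not isolated)
14 | 7-tert-butoxy-5,8-dihydroxy-3-methoxy-2-[3-methoxy-4-(triisopropylsilyloxy)phenyl]-4H-chromen-4-one | O=c1c(OC)c(-c3ccc(O[Si](C(C)C)(C(C)C)C(C)C)c(OC)c3)oc2c(O)c(OC(C)(C)C)cc(O)c12 | intermediate
15 | 7-tert-butoxy-3,5,8-trimethoxy-2-[3-methoxy-4-(triisopropylsilyloxy)phenyl]-4H-chromen-4-one | O=c1c(OC)c(-c3ccc(O[Si](C(C)C)(C(C)C)C(C)C)c(OC)c3)oc2c(OC)c(OC(C)(C)C)cc(OC)c12 | intermediate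
16 | 7-hydroxy-3,5,8-trimethoxy-2-[3-methoxy-4-(triisopropylsilyloxy)phenyl]-4H-chromen-4-one | O=c1c(OC)c(-c3ccc(O[Si](C(C)C)(C(C)C)C(C)C)c(OC)c3)oc2c(OC)c(O)cc(OC)c12 | intermediate
17 | 3,5,8-trimethoxy-2-[3-methoxy-4-(triisopropylsilyloxy)phenyl]-7-(3-methylbut-2-enyloxy)-4H-chromen-4-one | O=c1c(OC)c(-c3ccc(O[Si](C(C)C)(C(C)C)C(C)C)c(OC)c3)oc2c(OC)c(OCC=C(C)C)cc(OC)c12 | intermediate
18 | 2-(4-hydroxy-3-methoxyphenyl)-3,5,8-trimethoxy-7-(3-methylbut-2-enyloxy)-4H-chromen-4-one (4'-hydroxy-3,5,8,3'-tetramethoxy-7-prenyloxyflavone) | COc1cc(-c2oc3c(OC)c(OCC=C(C)C)cc(OC)c3c(=O)c2OC)ccc1O | target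

## Step count and least certain steps

Total: 11 steps. Longest linear sequence: 9 steps (steps 1, 2, 4, 6, 7, 8, 9, 10, 11, from 1 to 18).

**Step 7 (key step).** The vinylketene 12 may be diverted before carbon–carbon closure, by addition of the free hydroxyl or of a second molecule to the ketene, or by thermal loss of isobutene from the vinylogous tert-butyl ester. The electron-rich hydroquinone may also be oxidised during isolation. These risks arise because the pyranone C5=C6 bond has not served as the 2π partner before and may close more slowly than an arene or a simple alkene.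
- Fallback, setting out from 11: the tertiary hydroxyl is silylated (Me3SiCl, Et3N, CH2Cl2) to give 6-[2-tert-butoxy-4-oxo-1-(trimethylsilyloxy)cyclobut-2-en-1-yl]-3-methoxy-2-[3-methoxy-4-(triisopropylsilyloxy)phenyl]-4H-pyran-4-one F1. This is the known silyl ether variant of the rearrangement, which cannot lactonise and gives a mono-protected hydroquinone that cannot oxidise to the quinone.
- Heating F1 in toluene should give 7-tert-butoxy-5-hydroxy-3-methoxy-2-[3-methoxy-4-(triisopropylsilyloxy)phenyl]-8-(trimethylsilyloxy)-4H-chromen-4-one F2.
- Brief methanolysis (citric acid, MeOH) removes the labile aryl trimethylsilyl ether and returns the route to 14.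

**Step 6.** Deprotonation may compete at C5 (directed by the carbonyl), or the lithiated pyranone 10 may add to unreacted 6 or undergo ring opening, because a 4-pyranone is both a C–H acid and a Michael acceptor.
- Fallback, setting out from 6: zincation with (tmp)ZnCl·LiCl (tmp = 2,2,6,6-tetramethylpiperidide) in THF at 25 °C and quenching with I2 gives 6-iodo-3-methoxy-2-[3-methoxy-4-(triisopropylsilyloxy)phenyl]-4H-pyran-4-one F3. It can be purified and its constitution secured.
- Iodine–magnesium exchange with i-PrMgCl·LiCl at −40 °C then generates the C6 carbanion at a defined site without amine or excess base, and its addition to 9 returns the route to 11.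

**Step 1.** Halogenation may run on to a dibromide or stray to C5, and the vinylogous acyl bromide may hydrolyse on work-up, because the hydroxypyranone is an activated, polyfunctional enol.
- Fallback, setting out from 1: O-methylation (MeI, K2CO3) gives 3-methoxy-4H-pyran-4-one F4.
- Deprotonative zincation of F4 at C2, the C–H flanked by the ring oxygen and the methoxy-bearing carbon, with (tmp)ZnCl·LiCl, followed by I2, gives 2-iodo-3-methoxy-4H-pyran-4-one F5.
- Suzuki coupling of F5 with 5 under the conditions of step 4 returns the route to 6. This replaces electrophilic substitution by C–H metalation.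

**Step 8.** Alkylation of the chelated C5 hydroxyl is slow, and during the long heating with carbonate the silyl group may migrate or be lost from O4', which would then be methylated irreversibly.
- Fallback, setting out from 11: the tertiary alcohol is methylated under non-phenoxide conditions (MeI, Ag2O, K2CO3, MeCN) to give 6-(2-tert-butoxy-1-methoxy-4-oxocyclobut-2-en-1-yl)-3-methoxy-2-[3-methoxy-4-(triisopropylsilyloxy)phenyl]-4H-pyran-4-one F6.
- Thermolysis in toluene then delivers the C8 methyl ether directly as 7-tert-butoxy-5-hydroxy-3,8-dimethoxy-2-[3-methoxy-4-(triisopropylsilyloxy)phenyl]-4H-chromen-4-one F7.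
- A single methylation of the remaining chelated phenol with MeI and Ag2O in CHCl3, which leaves silyl ethers untouched, returns the route to 15.

## Further compounds

F1 | step 7 | 6-[2-tert-butoxy-4-oxo-1-(trimethylsilyloxy)cyclobut-2-en-1-yl]-3-methoxy-2-[3-methoxy-4-(triisopropylsilyloxy)phenyl]-4H-pyran-4-one (racemic) | C[Si](C)(C)OC1(c2cc(=O)c(OC)c(-c3ccc(O[Si](C(C)C)(C(C)C)C(C)C)c(OC)c3)o2)C(OC(C)(C)C)=CC1=O
F2 | step 7 | 7-tert-butoxy-5-hydroxy-3-methoxy-2-[3-methoxy-4-(triisopropylsilyloxy)phenyl]-8-(trimethylsilyloxy)-4H-chromen-4-one | O=c1c(OC)c(-c3ccc(O[Si](C(C)C)(C(C)C)C(C)C)c(OC)c3)oc2c(O[Si](C)(C)C)c(OC(C)(C)C)cc(O)c12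
F3 | step 6 | 6-iodo-3-methoxy-2-[3-methoxy-4-(triisopropylsilyloxy)phenyl]-4H-pyran-4-one | COc1c(-c2ccc(O[Si](C(C)C)(C(C)C)C(C)C)c(OC)c2)oc(I)cc1=O
F4 | step 1 | 3-methoxy-4H-pyran-4-one | COc1coccc1=O
F5 | step 1 | 2-iodo-3-methoxy-4H-pyran-4-one | COc1c(I)occc1=O
F6 | step 8 | 6-(2-tert-butoxy-1-methoxy-4-oxocyclobut-2-en-1-yl)-3-methoxy-2-[3-methoxy-4-(triisopropylsilyloxy)phenyl]-4H-pyran-4-one (racemic) | COC1(c2cc(=O)c(OC)c(-c3ccc(O[Si](C(C)C)(C(C)C)C(C)C)c(OC)c3)o2)C(OC(C)(C)C)=CC1=O
F7 | step 8 | 7-tert-butoxy-5-hydroxy-3,8-dimethoxy-2-[3-methoxy-4-(triisopropylsilyloxy)phenyl]-4H-chromen-4-one | O=c1c(OC)c(-c3ccc(O[Si](C(C)C)(C(C)C)C(C)C)c(OC)c3)oc2c(OC)c(OC(C)(C)C)cc(O)c12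
A1 | alternative 1 | 1-[2,5-dimethoxy-4-(3-methylbut-2-enyloxy)phenyl]-2-methoxy-3-[3-methoxy-4-(methoxymethoxy)phenyl]propane-1,3-dione | COc1cc(OCC=C(C)C)c(OC)cc1C(=O)C(OC)C(=O)c1ccc(OCOC)c(OC)c1
A2 | alternative 1 | 3-methoxy-2-[3-methoxy-4-(methoxymethoxy)phenyl]-7-(3-methylbut-2-enyloxy)chromene-4,5,8-trione | COC1=C(c2ccc(OCOC)c(OC)c2)OC2=C(C1=O)C(=O)C=C(OCC=C(C)C)C2=O
A3 | alternative 2 | (E)-3-[3-(benzyloxy)-2,5-dimethoxyphenoxy]-2-methoxy-3-[3-methoxy-4-(tosyloxy)phenyl]acrylic acid | OC(=O)/C(OC)=C(\Oc1cc(OC)cc(OCc2ccccc2)c1OC)c1ccc(OS(=O)(=O)c2ccc(C)cc2)c(OC)c1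
A4 | alternative 2 | 7-benzyloxy-3,5,8-trimethoxy-2-[3-methoxy-4-(tosyloxy)phenyl]chromen-4-one | O=c1c(OC)c(-c3ccc(OS(=O)(=O)c4ccc(C)cc4)c(OC)c3)oc2c(OC)c(OCc4ccccc4)cc(OC)c12
A5 | alternative 3 | pentacarbonyl{methoxy[5-methoxy-6-(3-methoxy-4-(methoxymethoxy)phenyl)-4-oxo-4H-pyran-3-yl]methylidene}chromium | COC(c1coc(-c2ccc(OCOC)c(OC)c2)c(OC)c1=O)=[Cr](=C=O)(=C=O)(=C=O)(=C=O)=C=O
A6 | alternative 3 | 2-ethynyl-4,4,5,5-tetramethyl-1,3,2-dioxaborolane | C#CB1OC(C)(C)C(C)(C)O1
A7 | alternative 3 | 8-hydroxy-3,5-dimethoxy-2-[3-methoxy-4-(methoxymethoxy)phenyl]-7-(4,4,5,5-tetramethyl-1,3,2-dioxaborolan-2-yl)chromen-4-one | O=c1c(OC)c(-c3ccc(OCOC)c(OC)c3)oc2c(O)c(B4OC(C)(C)C(C)(C)O4)cc(OC)c12
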